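The chemist at the spring flask asked me what it held at 10 h and which remedy paid.

in all of them: substrate 0.55 M

| run | coupling partner | protic impurity | temperature | remark | time |
|---|---|---|---|---|---|
| spring | 2.2 M | 0.055 M | 80 °C | the very flask that is asked about, followed so far |  |
| midnight | 2.2 M | 0.083 M | 75 °C | run made earlier |  |
| flask | 2.20 M | 0.0550 M | 80 °C |  | 10 h |

Both flasks started from the same substrate with 4.00 equivalents of coupling partner, so I expected a long rise, but the readings stopped rising.

| run | time / h | target / % |
|---|---|---|
| spring | 0.500 | 30.6 |
| spring | 1.00 | 34.7 |
| spring | 2.50 | 37.3 |
| spring | 6.00 | 36.7 |
| midnight | 0.833 | 30.8 |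
| midnight | 2.00 | 34.3 |
| midnight | 4.00 | 36.9 |
| midnight | 10.0 | 36.8 |

(scatter of a reading: 0.5 percentage points)

The spring flask moved by −0.6 percentage points between 2.50 h and 6.00 h, so I took the mean of those two readings as its plateau, 37.0 %. The midnight run was cooler and held more protic impurity. Its first reading, 30.8 % at 0.833 h, lay close to the spring reading of 30.6 % at 0.500 h, and the mean of its last two readings gave a plateau of 36.9 %. So the clock had moved and the split had not, though those two changes are confounded.

I therefore read the plateau as a fork under kinetic control: substrate goes to target at first order in substrate and to a loss at second order, and that loss holds the other 63.0 %. The share to target is then a fixed level over the sum of that level and the substrate present. Replacing the falling substrate by its mean, half the charge, gave 0.162 M as the break-even substrate, the level at which the two ways use substrate equally fast. Integrating the share over the fall instead gave 43.5 % with that level, so the mean overstates it.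

- north: at 10 h take out 90 % of the target then present, then wait 5.0 h
- south-west: at 10 h raise the temperature by 20 K, then wait 5.0 h
- north-west: change nothing and wait 5.0 h more

* target, in percent of the substrate first charged, at 10 h
* the remedy with the largest gain of target, or "none" below 2 percentage points (north / south-west / north-west / none)
* target present, with what was taken out counted in, in percent of the substrate first charged, after south-west
* target present, with what was taken out counted in, in percent of the substrate first charged, after north-west

- what is taken out of target is counted as made

On this reading the split in the spring flask was made by about 2.50 h, so I committed to 37.0 % at 10 h, the same after south-west and north-west, and to none as the answer on the best remedy.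

The forecast gave 37 % (36.4 % to 37.5 %), 37 % after south-west (34.5 % to 39 %), 37 % after north-west (36.3 % to 37.7 %) and north as best remedy, saying “I read the plateau as equilibrium”, and there it differed from my reckoning.

The spring flask held 37.1 % of target at 10 h, beside 62.6 % of side product and 0.29 % of substrate, and the best remedy was none, with 37.1 % after south-west and 37.1 % after north-west.

    substrate + coupling partner → target (k = 0.0191 L mol⁻¹ min⁻¹, Ea = 88.0 kJ mol⁻¹)
    2 substrate → side product (k = 0.148 L mol⁻¹ min⁻¹, Ea = 85.0 kJ mol⁻¹)
    coupling partner + protic impurity → quenched reagent (k = 1.97 L mol⁻¹ min⁻¹, Ea = 71.0 kJ mol⁻¹)
    coupling partner → decomposed reagent (k = 0.0102 min⁻¹, Ea = 105 kJ mol⁻¹)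
    (constants at 80 °C)

The break-even substrate over the charge gave 0.294 for target against side product at the start of the spring flask, and the rates stood at 0.26. In the neighbour flask charged with 0.22 M of substrate, the break-even substrate gave 59.6 % of target, and that flask held 56.0 %.

The data come from a simulation with made-up constants, noise included.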